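**Retrosynthetic overview**

- The pyranone (C ring) is opened by retro-oxa-Michael to a 2'-hydroxychalcone. The chalcone is cut at the aryl–C(=O) bond into an A-ring aryl-lithium and a B-ring cinnamoyl Weinreb amide.
- The A ring is built, not alkylated: a Danheiser benzannulation (4π ring opening, [2+2], 4π ring opening, 6π electrocyclisation) joins 3-methoxycyclobutenone and a siloxyalkyne. The alkyne carbon that carries the side chain becomes C8.
- The siloxyalkyne comes from (R)-limonene (1): ring-selective ozonolysis, one-carbon alkyne homologation of the aldehyde (old ring C2 becomes aromatic C8), MeMgBr on the ketone (gives CMe2OH), and acetylide oxidation.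
- Stereochemistry: the side-chain (R) centre is limonene's C4 and is never touched. C2 forms in the last ring closure with no useful induction; the two C2 epimers are diastereomers and are separated, and the (2R) epimer is recycled.
- Ring order: A (benzannulation), B (purchased), C (last).

Assumption: 3-ethoxycyclobut-2-en-1-one, the Ohira–Bestmann reagent and diethyl (N-methoxy-N-methylcarbamoylmethyl)phosphonate are purchased. The target is (2S,2''R), matching the given SMILES.

**Route**

Step 1
Reactants: 1, (R)-(+)-limonene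
Product: 2, (3R)-6-oxo-3-(prop-1-en-2-yl)heptanal
Conditions: O3 (1.0 equiv, Sudan III end-point), CH2Cl2/MeOH, −78 °C; then Me2S, rt
Reagents that add atoms: ozone, [O-][O+]=O
Why: Criegee ozonolysis attacks the electron-rich trisubstituted ring alkene ahead of the 1,1-disubstituted isopropenyl group; the stereocentre is not α to either new carbonyl and is carried over unchanged.

Step 2
Reactants: 2
Product: 3, (5R)-5-(prop-1-en-2-yl)oct-7-yn-2-one
Conditions: Ohira–Bestmann reagent, K2CO3, MeOH, 0 °C to rt
Reagents that add atoms: dimethyl (1-diazo-2-oxopropyl)phosphonate, COP(=O)(OC)C(=[N+]=[N-])C(C)=O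
Why: Seyferth–Gilbert homologation under Ohira–Bestmann conditions converts only the aldehyde, leaving the methyl ketone; the old aldehyde carbon becomes the internal alkyne carbon, the future aromatic C8.

Step 3
Reactants: 3
Product: 4, (5R)-2-methyl-5-(prop-1-en-2-yl)oct-7-yn-2-ol
Conditions: MeMgBr (2.2 equiv), THF, −78 to 0 °C
Reagents that add atoms: methylmagnesium bromide, C[Mg]Br
Why: Grignard addition to the only carbonyl gives the CMe2OH terminus; the acetylenic C–H at most consumes reagent and is restored on work-up.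

Step 4
Reactants: 4
Product: 5, triethyl{[(5R)-2-methyl-5-(prop-1-en-2-yl)oct-7-yn-2-yl]oxy}silane
Conditions: TESOTf, 2,6-lutidine, CH2Cl2, −78 to 0 °C
Reagents that add atoms: triethylsilyl triflate, CC[Si](CC)(CC)OS(=O)(=O)C(F)(F)F
Why: silylation of the tertiary alcohol keeps it from quenching the bases of steps 5 and 11 and from trapping the ketene in step 7.

Step 5
Reactants: 5
Product: 6, (4R)-7-methyl-4-(prop-1-en-2-yl)-7-(triethylsilyloxy)-1-(triisopropylsilyloxy)oct-1-yne
Conditions: LiHMDS, THF, −78 °C; t-BuOOLi (t-BuOOH + LiHMDS), −78 to 0 °C; TIPSOTf, −78 °C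
Reagents that add atoms: tert-butyl hydroperoxide, CC(C)(C)OO; triisopropylsilyl triflate, CC(C)[Si](C(C)C)(C(C)C)OS(=O)(=O)C(F)(F)F
Why: Julia oxidation of the lithium acetylide by lithium tert-butyl peroxide gives the ynolate, which is O-silylated to the TIPS ynol ether; the peroxide is nucleophilic and does not touch the isopropenyl group.

Step 6
Reactants: 7, 3-ethoxycyclobut-2-en-1-one
Product: 8, 3-methoxycyclobut-2-en-1-one
Conditions: MeOH (solvent), cat. TsOH, rt
Reagents that add atoms: methanol, CO
Why: vinylogous ester exchange by addition–elimination at C3, driven by excess methanol.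

Step 7
Reactants: 6; 8 (1.5 equiv)
Product: 10, 5-methoxy-2-[(2R)-5-methyl-2-(prop-1-en-2-yl)-5-(triethylsilyloxy)hexyl]benzene-1,3-diol, formed via 9, its mono-TIPS ether 5-methoxy-2-[(2R)-…hexyl]-3-(triisopropylsilyloxy)phenol (not isolated)
Conditions: PhMe, 80 to 110 °C (sealed); then TBAF (1.1 equiv), THF, 0 °C
Reagents that add atoms: none
Why: Danheiser benzannulation: 4π electrocyclic opening of 8 gives (1-methoxyvinyl)ketene, which undergoes regioselective [2+2] with the nucleophilic alkyl-bearing carbon of 6, then 4π opening and 6π electrocyclisation. This places the side chain between OH and OTIPS and para to OMe; fluoride then cleaves only the aryl silyl ether.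

Step 8
Reactants: 10
Product: 11, 5-methoxy-1,3-bis(methoxymethoxy)-2-[(2R)-5-methyl-2-(prop-1-en-2-yl)-5-(triethylsilyloxy)hexyl]benzene
Conditions: NaH, MOMCl, DMF, 0 °C to rt
Reagents that add atoms: chloromethyl methyl ether, COCCl
Why: O-alkylation of both phenols gives a symmetric bis-MOM ether with two equivalent ring C–H bonds, each flanked by a metalation-directing OMOM and OMe.

Step 9
Reactants: 12, 2,4-dihydroxybenzaldehyde
Product: 13, 2,4-bis(methoxymethoxy)benzaldehyde
Conditions: MOMCl, i-Pr2NEt, CH2Cl2, 0 °C to reflux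
Reagents that add atoms: chloromethyl methyl ether, COCCl
Why: standard phenol protection; the chelated 2-OH needs the excess reagent and heating.

Step 10
Reactants: 13
Product: 14, (E)-3-[2,4-bis(methoxymethoxy)phenyl]-N-methoxy-N-methylprop-2-enamide
Conditions: (EtO)2P(O)CH2C(O)N(OMe)Me, NaH, THF, 0 °C to rt
Reagents that add atoms: diethyl (N-methoxy-N-methylcarbamoylmethyl)phosphonate, CCOP(=O)(OCC)CC(=O)N(C)OC
Why: Horner–Wadsworth–Emmons olefination with a stabilised phosphonate gives the E-enamide.

Step 11
Reactants: 11; 14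
Product: 15, (E)-3-[2,4-bis(methoxymethoxy)phenyl]-1-{6-methoxy-2,4-bis(methoxymethoxy)-3-[(2R)-5-methyl-2-(prop-1-en-2-yl)-5-(triethylsilyloxy)hexyl]phenyl}prop-2-en-1-one
Conditions: n-BuLi, THF, 0 °C, 1 h; then 14, −78 to 0 °C
Reagents that add atoms: none
Why: directed ortho-metalation between OMOM and OMe (either site is the same by symmetry), then 1,2-addition to the Weinreb amide, whose chelate releases the chalcone only on work-up; no TMEDA is used, to avoid allylic metalation of the isopropenyl group.

Step 12
Reactants: 15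
Product: 16, (2S)-2-(2,4-dihydroxyphenyl)-7-hydroxy-8-[(2R)-5-hydroxy-5-methyl-2-(prop-1-en-2-yl)hexyl]-5-methoxy-2,3-dihydro-4H-chromen-4-one (target)
Conditions: 1 M HCl, MeOH/THF, 25–40 °C, dark; then NaOAc, 50 °C; preparative HPLC
Reagents that add atoms: none
Why: mild acid removes the four MOM groups and the TES ether, and the twisted 2'-hydroxy-6'-methoxychalcone closes by 6-endo oxa-Michael addition. C2 is created here with essentially no induction from the remote side-chain centre (about 1:1), so the (2S,2''R) and (2R,2''R) diastereomers are separated by HPLC and the (2R) epimer is re-equilibrated (cat. piperidine, EtOH, 60 °C) and recycled.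

**Compound list**

1 | (R)-(+)-limonene | CC1=CC[C@@H](CC1)C(C)=C | starting material
2 | (3R)-6-oxo-3-(prop-1-en-2-yl)heptanal | C=C(C)[C@H](CCC(C)=O)CC=O | intermediate
3 | (5R)-5-(prop-1-en-2-yl)oct-7-yn-2-one | C=C(C)[C@H](CCC(C)=O)CC#C | intermediate
4 | (5R)-2-methyl-5-(prop-1-en-2-yl)oct-7-yn-2-ol | C=C(C)[C@H](CCC(C)(C)O)CC#C | intermediate
5 | TES ether of 4 | C=C(C)[C@H](CCC(C)(C)O[Si](CC)(CC)CC)CC#C | intermediate
6 | (4R)-7-methyl-4-(prop-1-en-2-yl)-7-(triethylsilyloxy)-1-(triisopropylsilyloxy)oct-1-yne | C=C(C)[C@H](CCC(C)(C)O[Si](CC)(CC)CC)CC#CO[Si](C(C)C)(C(C)C)C(C)C | intermediate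
7 | 3-ethoxycyclobut-2-en-1-one | CCOC1=CC(=O)C1 | starting material
8 | 3-methoxycyclobut-2-en-1-one | COC1=CC(=O)C1 | intermediate
9 | 5-methoxy-2-[(2R)-5-methyl-2-(prop-1-en-2-yl)-5-(triethylsilyloxy)hexyl]-3-(triisopropylsilyloxy)phenol | C=C(C)[C@H](CCC(C)(C)O[Si](CC)(CC)CC)Cc1c(O)cc(OC)cc1O[Si](C(C)C)(C(C)C)C(C)C | intermediate (not isolated)
10 | 5-methoxy-2-[(2R)-5-methyl-2-(prop-1-en-2-yl)-5-(triethylsilyloxy)hexyl]benzene-1,3-diol | C=C(C)[C@H](CCC(C)(C)O[Si](CC)(CC)CC)Cc1c(O)cc(OC)cc1O | intermediate
11 | bis-MOM ether of 10 | C=C(C)[C@H](CCC(C)(C)O[Si](CC)(CC)CC)Cc1c(OCOC)cc(OC)cc1OCOC | intermediate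
12 | 2,4-dihydroxybenzaldehyde | O=Cc1ccc(O)cc1O | starting material
13 | 2,4-bis(methoxymethoxy)benzaldehyde | O=Cc1ccc(OCOC)cc1OCOC | intermediate
14 | (E)-3-[2,4-bis(methoxymethoxy)phenyl]-N-methoxy-N-methylprop-2-enamide | CON(C)C(=O)/C=C/c1ccc(OCOC)cc1OCOC | intermediate
15 | protected (E)-chalcone | C=C(C)[C@H](CCC(C)(C)O[Si](CC)(CC)CC)Cc1c(OCOC)cc(OC)c(C(=O)/C=C/c2ccc(OCOC)cc2OCOC)c1OCOC | intermediate
16 | (2S)-2-(2,4-dihydroxyphenyl)-7-hydroxy-8-[(2R)-5-hydroxy-5-methyl-2-(prop-1-en-2-yl)hexyl]-5-methoxychroman-4-one | C=C(C)[C@H](CCC(C)(C)O)Cc1c(O)cc(OC)c2c1O[C@H](c1ccc(O)cc1O)CC2=O | target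

**Totals**

Total steps: 12. Longest linear sequence: 9 (steps 1, 2, 3, 4, 5, 7, 8, 11, 12).

**Steps most likely to fail**

1. Step 12. C2 is not controlled, so at best about half the material per pass is the (2S) epimer, and the remote diastereomers may need a polysaccharide HPLC phase to resolve. The acid can also cyclise a phenol or the tertiary alcohol onto the isopropenyl group, or drive the B-ring 2-OH toward a flavylium ion. Fallback: fix C2 before ring closure. Add the aryl-lithium from 11 to an enantiopure (R)-3-aryl-3-silyloxypropanoic Weinreb amide, then close O1–C2 by intramolecular Mitsunobu displacement with inversion to give (2S) directly.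

2. Step 7. The 3-alkoxycyclobutenone opens less readily than 3-alkyl analogues, the phenol product can be acylated by the ketene, and 6 is hydrolytically labile. Fallback: generate the same (1-methoxyvinyl)ketene at room temperature by photochemical Wolff rearrangement of 1-diazo-3-methoxybut-3-en-2-one in the presence of 6.

3. Step 5. Acetylide oxidation and silylation give moderate yields and the siloxyalkyne does not tolerate acidic silica. Fallback: Kowalski ester homologation. Oxidise 2 to the methyl ester (Pinnick, then TMSCHN2), add MeMgBr and TES as before, then treat with LiCHBr2, n-BuLi and TIPSOTf to reach 6 without an alkyne intermediate.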